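(The readings were computed from invented constants; noise was put on by code.)

Early on, target in the south-east run rose from 7% at 0.500 min to 27% at 1.00 min, a reading of 3.86 times for a doubling of time, so I took the rate to be climbing in step with time: an induction period.

| flask | substrate | precatalyst | remark |
|---|---|---|---|
| south-west | 0.026 M | 2.6 µM | the very flask that is asked about, followed so far |
| south-east | 0.017 M | 2.6 µM | run made earlier |
| flask | 0.026 M | 2.6 µM |  |

| run | time / min | target / % | substrate / % |
|---|---|---|---|
| south-west | 0.200 | 1 | 98 |
| south-west | 0.667 | 12 | 87 |
| south-west | 1.00 | 20 | 76 |
| south-west | 2.00 | 62 | 39 |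
| south-west | 2.50 | 77 | 21 |
| south-west | 3.00 | 83 | 16 |
| south-east | 0.500 | 7 | 90 |
| south-east | 1.00 | 27 | 72 |
| south-east | 1.50 | 48 | 51 |
| south-east | 2.00 | 69 | 34 |
| south-east | 2.50 | 75 | 27 |
| south-east | 3.00 | 82 | 17 |

(scatter of a reading: 2 percentage points)

- what was read earlier has a scatter of 2 percentage points, one standard deviation
- no earlier run changes the charge of precatalyst; that part of a forecast is a guess

- factor on the rate of making target when 10% of the substrate are converted if precatalyst is charged twice over
- factor on the rate when 10% of the substrate are converted if precatalyst is charged at 12 µM instead

I built the south-west flask up one process at a time. With the main step alone, the catalyst active from the start and the rate proportional to it (a guess, since no run varies the charge), the factors on the rate at fixed conversion equal the charge factors, 2 and 4.62.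

Then I added activation at a steady pace. Let L be the precatalyst charge, f the active share of the catalyst, x the conversion, t the time, and g(x) whatever the substrate does to the rate. Dividing the rate of conversion by g(x) puts time on one side only:

dx / g(x) = L·f·dt

The left side depends on conversion, so at fixed x the product L·f·t stays unchanged. Since f grows with t:

f ∝ 1/√L, and rate ∝ L·f ∝ √L

So the factor on the rate is S, the square root of the ratio of charges 2.15 at 12 µM, and 1.41 for a doubled charge.

Last, precatalyst drains, so f bends below its straight line, and more at the smaller charge, which reaches x later. I therefore committed to slightly above S in both cases.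

The forecast gave 1.5 and 2.4, a little higher than my S, on this ground: “It looks like clock-like activation of the precatalyst.”

The simulation gave 1.46 and 2.29.

    substrate + enzyme → target + enzyme, rate k1*[substrate]^2.5*[enzyme]/(1 + ([substrate]/Kh1)^2.5) (10.0 mM, k = 1.80 × 10⁷ M⁻²·⁵ s⁻¹)
    precatalyst → enzyme (k = 0.00920 s⁻¹)

In the south-west flask, where the half-life of precatalyst was 1.26 min, 10% conversion came earlier than that, at 0.645 min, and at that moment enzyme was 30.0% of the catalyst and precatalyst 70.0%. Dividing that enzyme share by S for the flask charged at 12 µM gives 14.0%, and the simulated share of enzyme at the same conversion with that charge is 14.8%.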